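## Retrosynthetic overview
1. The target comes from its bis-TBS ether. The last step only frees the two phenols.
2. C2–C3 is made by an anti-selective boron aldol of a regiodefined E enolate with methyl glyoxylate. Both stereocentres arise here, under a C2-symmetric diazaborolidine on boron.
3. The key bond is C3–aryl, formed in the same flask. The α-carbon of a terminal diazoketone acts as an α-keto cation (enolonium equivalent, N2 as leaving group) and takes the 4-silyloxyphenyl group from boron by a 1,2-shift. Two innately nucleophilic carbons are joined, and the enolate forms only on the C3 side.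
4. The diazoketone comes from 4-hydroxyphenylacetic acid, prenyl bromide and CH2N2. The B-aryl reagent comes from 4-bromophenyl TBS ether, BCl3 and the bis-sulfonamide.
5. No ring is built. Both benzene rings are bought, and the diazaborolidine is only a recoverable reagent ring.

Assumption: the controller in step 6 follows the chair model that explains its known ketone and ester boron aldols (axial N-sulfonyl group over the aldehyde hydrogen); both antipodes are equally available, and the one that gives 2R,3S is meant.

## Route

Step 1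
Reactants: 1 4-hydroxyphenylacetic acid; 2 prenyl bromide (1-bromo-3-methylbut-2-ene)
Product: 3 2-[4-hydroxy-3-(3-methylbut-2-enyl)phenyl]acetic acid
Conditions: KOH (2.2 equiv), H2O, 0 °C to rt, 16 h; 1 M HCl
Reagents that add atoms: none
Why: Phenoxide C-alkylation: in water the phenoxide oxygen is tied up by hydrogen bonds, so the soft allylic bromide is taken at its unsubstituted terminus by the ring carbon ortho to oxygen (para is blocked, both ortho sites are equivalent), and rearomatisation gives 3; no stereocentre is involved.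

Step 2
Reactants: 3 2-[4-hydroxy-3-(3-methylbut-2-enyl)phenyl]acetic acid
Product: 4 tert-butyldimethylsilyl 2-[4-(tert-butyldimethylsilyloxy)-3-(3-methylbut-2-enyl)phenyl]acetate
Conditions: TBSCl (2.3 equiv), imidazole, DMF, rt; pentane extraction, used without chromatography
Reagents that add atoms: tert-butyldimethylsilyl chloride CC(C)(C)[Si](C)(C)Cl
Why: Imidazole-promoted silylation caps the phenol for the boron chemistry and turns the acid into the silyl ester needed for a neutral acid chloride synthesis; no stereocentre is involved.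

Step 3
Reactants: 4 tert-butyldimethylsilyl 2-[4-(tert-butyldimethylsilyloxy)-3-(3-methylbut-2-enyl)phenyl]acetate
Product: 6 1-diazo-3-[4-(tert-butyldimethylsilyloxy)-3-(3-methylbut-2-enyl)phenyl]propan-2-one, via acid chloride 5 (not isolated)
Conditions: (COCl)2 (1.1 equiv), DMF (cat.), CH2Cl2, 0 °C to rt; evaporate; CH2N2 (3 equiv), Et2O, 0 °C
Reagents that add atoms: diazomethane C=[N+]=[N-]; oxalyl chloride ClC(=O)C(=O)Cl (chlorine of 5)
Why: The chloroiminium salt from (COCl)2 and DMF converts a silyl ester into the acid chloride with TBSCl instead of HCl as by-product, so the prenyl alkene and the aryl silyl ether survive, and excess CH2N2 is then C-acylated as in the first stage of the Arndt–Eistert sequence.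

Step 4
Reactants: 7 (4-bromophenoxy)(tert-butyl)dimethylsilane
Product: 9 tributyl[4-(tert-butyldimethylsilyloxy)phenyl]stannane, via aryllithium 8 (not isolated)
Conditions: n-BuLi, THF, −78 °C; Bu3SnCl, −78 °C to rt
Reagents that add atoms: tributyltin chloride CCCC[Sn](Cl)(CCCC)CCCC; n-butyllithium [Li]CCCC (lithium of 8)
Why: Bromine–lithium exchange followed by trapping of the aryllithium at tin; the para silyl ether cannot migrate and tolerates n-BuLi at −78 °C.

Step 5
Reactants: 9 tributyl[4-(tert-butyldimethylsilyloxy)phenyl]stannane; 10 threo-N,N'-bis(4-methylphenylsulfonyl)-1,2-diphenylethane-1,2-diamine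
Product: 12 trans-2-[4-(tert-butyldimethylsilyloxy)phenyl]-4,5-diphenyl-1,3-bis(4-methylphenylsulfonyl)-1,3,2-diazaborolidine (used as crude solution), via aryldichloroborane 11 (not isolated)
Conditions: BCl3 (1.0 equiv), CH2Cl2, −78 °C to rt; 10 (1.0 equiv), CH2Cl2, rt to 40 °C; volatiles off in vacuo
Reagents that add atoms: boron trichloride ClB(Cl)Cl
Why: Ipso tin–boron exchange of an electron-rich arylstannane with BCl3 is fast and clean, and the two B–Cl bonds of 11 then condense with the acidic sulfonamide N–H groups under loss of HCl in the way the parent 2-bromodiazaborolidine and B-aryl N-sulfonyl oxazaborolidinones are made; the two stereocentres of 10 are not touched.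

Step 6
Reactants: 12 B-aryl trans-diazaborolidine (the enantiomer that delivers the 2R,3S aldol); 6 1-diazo-3-[4-(tert-butyldimethylsilyloxy)-3-(3-methylbut-2-enyl)phenyl]propan-2-one; 13 methyl glyoxylate (distilled from P2O5 before use)
Product: 16 methyl (2R,3S)-3-[4-(tert-butyldimethylsilyloxy)phenyl]-5-[4-(tert-butyldimethylsilyloxy)-3-(3-methylbut-2-enyl)phenyl]-2-hydroxy-4-oxopentanoate, via boron enolate 14 (not isolated), via boron aldolate 15 (not isolated)
Conditions: 12 (1.15 equiv), 6, CH2Cl2, −78 to 0 °C until N2 stops; −78 °C, 13 (2 equiv), 2 h; pH 7 buffer, MeOH; 10 filtered off and reused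
Reagents that add atoms: none
Why: Proposed new method: the diazo carbon of 6 adds to the Lewis-acidic boron of 12, and in the ate complex the aryl group (the only carbon ligand on boron) shifts to this carbon while N2 leaves, so the ketone α-carbon acts as an α-keto cation (enolonium equivalent) and is joined to an aryl carbon that is itself a nucleophile; the α-boryl ketone tautomerises to the regiodefined E(O) enolate 14, which deprotonation of the unsymmetrical dibenzyl ketone could not give, and 14 adds to 13 through a Zimmerman–Traxler chair (aryl and CO2Me equatorial give 2,3-anti, and the required controller enantiomer with its axial N-sulfonyl group over the aldehyde hydrogen exposes the face that leads to 2R,3S); the closest known reactions are the Hooz reaction of alkyl- and arylboranes with α-diazocarbonyl compounds, its anti-selective multicomponent aldol and Mannich versions, and the diazaborolidine-controlled boron aldol.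

Step 7
Reactants: 16 methyl (2R,3S)-3-[4-(tert-butyldimethylsilyloxy)phenyl]-5-[4-(tert-butyldimethylsilyloxy)-3-(3-methylbut-2-enyl)phenyl]-2-hydroxy-4-oxopentanoate
Product: 17 methyl (2R,3S)-2-hydroxy-5-[4-hydroxy-3-(3-methylbut-2-enyl)phenyl]-3-(4-hydroxyphenyl)-4-oxopentanoate
Conditions: HF·pyridine, pyridine, THF, 0 °C
Reagents that add atoms: none
Why: Fluoride-driven cleavage of aryl silyl ethers is fast at 0 °C, and the weakly acidic pyridine-buffered medium avoids enolisation at C3, retro-aldol cleavage, loss of water and chroman formation from the ortho-prenylphenol, so both stereocentres are kept.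

## Compound list
1 | 4-hydroxyphenylacetic acid | OC(=O)Cc1ccc(O)cc1 | starting material
2 | prenyl bromide | CC(C)=CCBr | starting material
3 | 2-[4-hydroxy-3-(3-methylbut-2-enyl)phenyl]acetic acid | CC(C)=CCc1cc(CC(=O)O)ccc1O | intermediate
4 | TBS ester and TBS ether of 3 | CC(C)=CCc1cc(CC(=O)O[Si](C)(C)C(C)(C)C)ccc1O[Si](C)(C)C(C)(C)C | intermediate
5 | 2-[4-(tert-butyldimethylsilyloxy)-3-(3-methylbut-2-enyl)phenyl]acetyl chloride | CC(C)=CCc1cc(CC(=O)Cl)ccc1O[Si](C)(C)C(C)(C)C | intermediate
6 | 1-diazo-3-[4-(tert-butyldimethylsilyloxy)-3-(3-methylbut-2-enyl)phenyl]propan-2-one | CC(C)=CCc1cc(CC(=O)C=[N+]=[N-])ccc1O[Si](C)(C)C(C)(C)C | intermediate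
7 | (4-bromophenoxy)(tert-butyl)dimethylsilane | CC(C)(C)[Si](C)(C)Oc1ccc(Br)cc1 | starting material
8 | 4-(tert-butyldimethylsilyloxy)phenyllithium | [Li]c1ccc(O[Si](C)(C)C(C)(C)C)cc1 | intermediate
9 | tributyl[4-(tert-butyldimethylsilyloxy)phenyl]stannane | CCCC[Sn](CCCC)(CCCC)c1ccc(O[Si](C)(C)C(C)(C)C)cc1 | intermediate
10 | threo-N,N'-bis(4-methylphenylsulfonyl)-1,2-diphenylethane-1,2-diamine (one enantiomer; the controller is drawn without stereodescriptors throughout) | Cc1ccc(cc1)S(=O)(=O)NC(c1ccccc1)C(c1ccccc1)NS(=O)(=O)c1ccc(C)cc1 | starting material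
11 | dichloro[4-(tert-butyldimethylsilyloxy)phenyl]borane | ClB(Cl)c1ccc(O[Si](C)(C)C(C)(C)C)cc1 | intermediate
12 | trans-2-[4-(tert-butyldimethylsilyloxy)phenyl]-4,5-diphenyl-1,3-bis(4-methylphenylsulfonyl)-1,3,2-diazaborolidine | CC(C)(C)[Si](C)(C)Oc1ccc(cc1)B1N(S(=O)(=O)c2ccc(C)cc2)C(c2ccccc2)C(c2ccccc2)N1S(=O)(=O)c1ccc(C)cc1 | intermediate
13 | methyl glyoxylate | COC(=O)C=O | starting material
14 | (E)-enolate, O-bound to the trans-diazaborolidine boron; aryl on C3 trans to O and cis to the benzyl CH2 | CC(C)(C)[Si](C)(C)Oc1ccc(cc1)/C=C(\Cc1ccc(O[Si](C)(C)C(C)(C)C)c(CC=C(C)C)c1)OB1N(S(=O)(=O)c2ccc(C)cc2)C(c2ccccc2)C(c2ccccc2)N1S(=O)(=O)c1ccc(C)cc1 | intermediate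
15 | (2R,3S)-aldolate, C2 oxygen bound to the trans-diazaborolidine boron | COC(=O)[C@H](OB1N(S(=O)(=O)c2ccc(C)cc2)C(c2ccccc2)C(c2ccccc2)N1S(=O)(=O)c1ccc(C)cc1)[C@@H](C(=O)Cc1ccc(O[Si](C)(C)C(C)(C)C)c(CC=C(C)C)c1)c1ccc(O[Si](C)(C)C(C)(C)C)cc1 | intermediate
16 | methyl (2R,3S)-3-[4-(tert-butyldimethylsilyloxy)phenyl]-5-[4-(tert-butyldimethylsilyloxy)-3-(3-methylbut-2-enyl)phenyl]-2-hydroxy-4-oxopentanoate | COC(=O)[C@H](O)[C@@H](C(=O)Cc1ccc(O[Si](C)(C)C(C)(C)C)c(CC=C(C)C)c1)c1ccc(O[Si](C)(C)C(C)(C)C)cc1 | intermediate
17 | methyl (2R,3S)-2-hydroxy-5-[4-hydroxy-3-(3-methylbut-2-enyl)phenyl]-3-(4-hydroxyphenyl)-4-oxopentanoate | COC(=O)[C@H](O)[C@@H](C(=O)Cc1ccc(O)c(CC=C(C)C)c1)c1ccc(O)cc1 | target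

## Step count and risks
Total steps: 7. Longest linear sequence: 5 (steps 1, 2, 3, 6, 7).

**Most likely to fail: step 6.**
- The boron of 12 may be too hindered for ate formation.
- A nitrogen ligand may migrate instead of the aryl group.
- The E enolate may leak to Z and give the syn isomer.
- The facial control is untested with glyoxylate.

The fallback sets out from 11 and 6 and comes back at 16. The arylation is run with the small, strongly Lewis-acidic aryldichloroborane 11 itself, the reagent class for which aryl transfer to diazocarbonyl compounds is established. This gives the achiral dichloroboron enolate F1. Addition of 13 and hydrolysis give the racemic anti-aldol F2. Absolute configuration then comes from an enzymatic kinetic resolution instead of from boron. Pseudomonas cepacia lipase and vinyl acetate acetylate the (2S,3R)-enantiomer, the fast one by the Kazlauskas rule with CO2Me as the medium group, to the acetate F3. Unreacted 16 is separated by chromatography.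

**Second: step 5.** The HCl set free during ring closure may protodeboronate the electron-rich aryl–boron bond or attack the silyl ether, and closure on the less electrophilic ArBCl2 may stall. The fallback sets out from 10 and 9 and comes back at 12. The order of bond formation at boron is reversed. First 10 is condensed with BBr3 to the known bromodiazaborolidine F4 and the hydrogen halide is pumped off. The aryl group is then brought in last by tin–boron exchange with 9, so the aryl–boron bond never meets acid.

**Third: step 1.** O-alkylation, diprenylation and hydrolysis of the bromide keep the yield low. The fallback sets out from 1 and comes back at 3. The position is fixed by a halogen instead of by the ambident phenoxide. Br2 in AcOH gives 3-bromo-4-hydroxyphenylacetic acid F5. Suzuki–Miyaura coupling with 3-methylbut-2-enylboronic acid pinacol ester (Pd(OAc)2, bulky biarylphosphine chosen for attack at the unsubstituted allyl terminus, K3PO4, THF/H2O) then puts the prenyl group on that carbon.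

## Further compounds
F1 | step 6 | (E)-dichloroboron enolate | CC(C)(C)[Si](C)(C)Oc1ccc(cc1)/C=C(\Cc1ccc(O[Si](C)(C)C(C)(C)C)c(CC=C(C)C)c1)OB(Cl)Cl
F2 | step 6 | racemic anti-aldol, 1:1 mixture of 16 and its (2S,3R)-enantiomer | COC(=O)[C@H](O)[C@@H](C(=O)Cc1ccc(O[Si](C)(C)C(C)(C)C)c(CC=C(C)C)c1)c1ccc(O[Si](C)(C)C(C)(C)C)cc1.COC(=O)[C@@H](O)[C@H](C(=O)Cc1ccc(O[Si](C)(C)C(C)(C)C)c(CC=C(C)C)c1)c1ccc(O[Si](C)(C)C(C)(C)C)cc1
F3 | step 6 | (2S,3R)-2-acetate of the unwanted enantiomer | COC(=O)[C@@H](OC(C)=O)[C@H](C(=O)Cc1ccc(O[Si](C)(C)C(C)(C)C)c(CC=C(C)C)c1)c1ccc(O[Si](C)(C)C(C)(C)C)cc1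
F4 | step 5 | trans-2-bromo-4,5-diphenyl-1,3-bis(4-methylphenylsulfonyl)-1,3,2-diazaborolidine | BrB1N(S(=O)(=O)c2ccc(C)cc2)C(c2ccccc2)C(c2ccccc2)N1S(=O)(=O)c1ccc(C)cc1
F5 | step 1 | 3-bromo-4-hydroxyphenylacetic acid | OC(=O)Cc1ccc(O)c(Br)c1
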